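**Retrosynthetic overview**
1. The target is cut at the Z-olefin C7=C8 (Z-selective cross-metathesis, then acetal hydrolysis) into a vinyl-substituted ring A lactone carrying C6 and a protected C8–C16 polyol alkene.
2. The vinyl lactone comes from hex-1-en-5-yne and acrylic acid in one pot: rhodium-catalysed propargylic C–H acyloxylation makes O1–C6 and sets C6, and ring-closing metathesis makes C3=C4 and closes ring A.
3. Enabling feature: C6 of ring A bears O1 and is at once allylic to C7=C8 and homoallylic to C4, so ring A plus C7/C8 is a hexa-1,5-dien-3-yl acrylate, the direct product of adding the acid across the enyne.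
4. The polyol comes from a 1,5-anti boron aldol (C13–C14) and an Evans–Tishchenko reduction (sets C12, puts the acetate on O14) of a methyl ketone whose C10 carbinol is set by an iridium-catalysed allylation.
5. Ring order: ring A (the δ-lactone, the only ring of the target) is formed first, in step 1; a temporary 1,3-dioxane over O10/O12 is made in step 7 and cleaved in step 9.

Key step: step 1

Remark on numbering: atoms are numbered O1, C2 (carbonyl), C3=C4, C5, C6 in the lactone and on along the side chain (C7=C8, C9, C10–OH, C11, C12–OH, C13, C14–OAc, C15, C16, phenyl).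
Remark on the ligand-controlled steps 1 and 2: the antipode of the chiral diphosphine is the one that delivers the configuration drawn; the sense of induction is to be confirmed on the first run.

**Step 1**
Reactants: 1 hex-1-en-5-yne; 2 acrylic acid
Product: 5 (S)-6-vinyl-5,6-dihydro-2H-pyran-2-one, via hexa-1,2,5-triene 3 (not isolated), via (S)-hexa-1,5-dien-3-yl acrylate 4 (not isolated)
Conditions: 1 (1.2 equiv), [Rh(cod)Cl]2 (2.5 mol%), Cp-DIOP (6 mol%), ClCH2CH2Cl, 40 °C; solvent swap to CH2Cl2 (0.01 M), first-generation Grubbs catalyst RuCl2(PCy3)2(=CHPh) (8 mol%), Ti(OiPr)4 (0.3 equiv), 40 °C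
Reagents that add atoms: none
Why: Acrylic acid adds oxidatively to monovalent rhodium to give a rhodium hydride that isomerises the terminal alkyne of 1 to allene 3 and hydrometalates it to a π-allyl rhodium carboxylate, whose inner-sphere reductive elimination at the substituted allyl terminus forms the O1–C6 bond and gives branched ester 4; the closest known reaction type is the redox-neutral, enantioselective rhodium/DIOP coupling of terminal alkynes or allenes with carboxylic acids to branched allylic esters. Without isolation of 4, the ruthenium alkylidene loads on the unhindered homoallylic vinyl group and closes onto the acrylate through a ruthenacyclobutane with loss of ethylene, forming C3=C4; the closest precedent is acrylate ring-closing metathesis of homoallylic acrylates to 5,6-dihydropyran-2-ones. The only ring, six-membered ring A, is closed in this metathesis event, and its size enforces the cis C3=C4 geometry. The single new stereocenter, C6, is set in the C–O reductive elimination under control of the C2-symmetric diphosphine on rhodium and is not touched by the metathesis. The step needs branched over linear ester (secured by the inner-sphere allyl mechanism of this catalyst class), reductive elimination faster than β-hydride loss from the doubly allylic C5 (favoured by mild temperature), and six- over five-membered closure (secured because the vinyl group next to the acyloxy-bearing C6 is sterically and electronically deactivated, so initiation occurs at the homoallylic olefin).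

**Step 2**
Reactants: 6 2-(2-methyl-1,3-dioxolan-2-yl)ethanol; 7 allyl acetate
Product: 8 (R)-1-(2-methyl-1,3-dioxolan-2-yl)pent-4-en-2-ol
Conditions: [Ir(cod)Cl]2 (2.5 mol%), SEGPHOS (5 mol%), 4-chloro-3-nitrobenzoic acid (10 mol%), Cs2CO3 (20 mol%), THF, 100 °C, sealed tube
Reagents that add atoms: none
Why: Krische allylation (iridium-catalysed transfer-hydrogenative carbonyl allylation): the cyclometalated π-allyl iridium benzoate dehydrogenates the primary alcohol to the aldehyde in situ and adds the allyl group through a closed chair-like transition state, so the chiral diphosphine on iridium sets the C10 carbinol as R while the ketal is inert to the weakly basic medium.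

**Step 3**
Reactants: 8 (R)-1-(2-methyl-1,3-dioxolan-2-yl)pent-4-en-2-ol
Product: 9 2-{(R)-2-[(4-methoxybenzyl)oxy]pent-4-en-1-yl}-2-methyl-1,3-dioxolane
Conditions: NaH, 4-methoxybenzyl chloride, Bu4NI (cat.), THF/DMF, 0 °C to rt
Reagents that add atoms: 4-methoxybenzyl chloride, COc1ccc(CCl)cc1
Why: Williamson etherification of the sodium alkoxide with the benzylic chloride, in which the stereocenter is not involved and the ketal and alkene are inert to NaH.

**Step 4**
Reactants: 9 2-{(R)-2-[(4-methoxybenzyl)oxy]pent-4-en-1-yl}-2-methyl-1,3-dioxolane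
Product: 10 (R)-4-[(4-methoxybenzyl)oxy]hept-6-en-2-one
Conditions: 1 M aq. HCl, THF, rt
Reagents that add atoms: water, O
Why: Acid-catalysed ketal hydrolysis liberates the methyl ketone, the PMB ether and terminal alkene surviving dilute acid at room temperature and the mild conditions avoiding β-elimination of the C10 alkoxy group.

**Step 5**
Reactants: 10 (R)-4-[(4-methoxybenzyl)oxy]hept-6-en-2-one; 11 3-phenylpropanal
Product: 12 (3R,7R)-3-hydroxy-7-[(4-methoxybenzyl)oxy]-1-phenyldec-9-en-5-one
Conditions: (c-Hex)2BCl, Et3N, Et2O, 0 °C; 11, −78 to −20 °C; then MeOH, pH 7 buffer, 30% H2O2, 0 °C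
Reagents that add atoms: none
Why: Boron-mediated methyl ketone aldol reaction with 1,5-anti induction: kinetic enolisation on the methyl side and addition through a boat-like transition state in which the β-PMB ether oxygen contacts the aldehyde formyl hydrogen, so that the existing C10 stereocenter sets the new C14 carbinol as R (1,5-anti).

**Step 6**
Reactants: 12 (3R,7R)-3-hydroxy-7-[(4-methoxybenzyl)oxy]-1-phenyldec-9-en-5-one
Product: 13 (3R,5R,7R)-5-hydroxy-7-[(4-methoxybenzyl)oxy]-1-phenyldec-9-en-3-yl acetate
Conditions: SmI2 (0.3 equiv), MeCHO (8 equiv), THF, −10 °C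
Reagents that add atoms: acetaldehyde, CC=O
Why: Evans–Tishchenko reduction: the C14 hydroxyl forms a hemiacetal with acetaldehyde and, in a samarium-bound six-membered chair transition state, delivers its hydride intramolecularly to the C12 ketone, setting C12 as R (1,3-anti to C14) and leaving the acetate regiospecifically on the C14 oxygen in the same operation.

**Step 7**
Reactants: 13 (3R,5R,7R)-5-hydroxy-7-[(4-methoxybenzyl)oxy]-1-phenyldec-9-en-3-yl acetate
Product: 14 (R)-1-[(2R,4R,6R)-6-allyl-2-(4-methoxyphenyl)-1,3-dioxan-4-yl]-4-phenylbutan-2-yl acetate (all-cis dioxane)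
Conditions: DDQ (1.2 equiv), 4 Å molecular sieves, CH2Cl2, 0 °C
Reagents that add atoms: none
Why: DDQ oxidative acetalisation: hydride abstraction from the PMB methylene gives an oxocarbenium ion that is trapped by the syn C12 hydroxyl to close a six-membered 1,3-dioxane whose new acetal center adopts the all-equatorial chair under substrate control, so both hydroxyls are masked without a new protecting reagent and the acetate and alkene are untouched.

**Step 8**
Reactants: 14 (R)-1-[(2R,4R,6R)-6-allyl-2-(4-methoxyphenyl)-1,3-dioxan-4-yl]-4-phenylbutan-2-yl acetate; 5 (S)-6-vinyl-5,6-dihydro-2H-pyran-2-one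
Product: 15 (R)-1-[(2R,4R,6R)-2-(4-methoxyphenyl)-6-{(Z)-3-[(S)-6-oxo-3,6-dihydro-2H-pyran-2-yl]allyl}-1,3-dioxan-4-yl]-4-phenylbutan-2-yl acetate
Conditions: 5 (3 equiv), Ru(NO3)[κ2(C,C)-1-(adamantan-1-yl)-3-(2,6-diisopropylphenyl)-4,5-dihydroimidazol-2-ylidene, cyclometalated at adamantyl](=CH-C6H4-2-OiPr) (7.5 mol%), THF, 35 °C, static vacuum
Reagents that add atoms: none
Why: Z-selective olefin cross-metathesis, precedented for allylic-substituted terminal olefins with this catalyst class: the C,C-chelated ruthenium alkylidene forms side-bound metallacyclobutanes in which both substituents point away from the N-aryl group, giving the Z C7=C8 olefin under kinetic control, while the conjugated C3=C4 of the lactone is too electron-poor to react and the excess of 5 suppresses homodimerisation of 14.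

**Step 9**
Reactants: 15 (R)-1-[(2R,4R,6R)-2-(4-methoxyphenyl)-6-{(Z)-3-[(S)-6-oxo-3,6-dihydro-2H-pyran-2-yl]allyl}-1,3-dioxan-4-yl]-4-phenylbutan-2-yl acetate
Product: 16 (3R,5R,7R,9Z)-5,7-dihydroxy-10-[(2S)-6-oxo-3,6-dihydro-2H-pyran-2-yl]-1-phenyldec-9-en-3-yl acetate
Conditions: AcOH/THF/H2O (3:1:1), 35 °C
Reagents that add atoms: none
Why: Acid-catalysed acetal hydrolysis releases the C10 and C12 hydroxyls, while the secondary acetate, the allylic lactone C6–O1 bond and the Z-olefin are stable to aqueous acetic acid and no stereocenter is affected.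

**Compound list**
1 | hex-1-en-5-yne | C=CCCC#C | starting material
2 | acrylic acid | C=CC(=O)O | starting material
3 | hexa-1,2,5-triene | C=C=CCC=C | intermediate
4 | (S)-hexa-1,5-dien-3-yl acrylate | C=CC(=O)O[C@@H](CC=C)C=C | intermediate
5 | (S)-6-vinyl-5,6-dihydro-2H-pyran-2-one | C=C[C@@H]1CC=CC(=O)O1 | intermediate
6 | 2-(2-methyl-1,3-dioxolan-2-yl)ethanol | CC1(CCO)OCCO1 | starting material
7 | allyl acetate | C=CCOC(C)=O | starting material
8 | (R)-1-(2-methyl-1,3-dioxolan-2-yl)pent-4-en-2-ol | CC1(C[C@H](O)CC=C)OCCO1 | intermediate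
9 | 2-{(R)-2-[(4-methoxybenzyl)oxy]pent-4-en-1-yl}-2-methyl-1,3-dioxolane | CC1(C[C@H](OCc2ccc(OC)cc2)CC=C)OCCO1 | intermediate
10 | (R)-4-[(4-methoxybenzyl)oxy]hept-6-en-2-one | CC(=O)C[C@H](OCc1ccc(OC)cc1)CC=C | intermediate
11 | 3-phenylpropanal | O=CCCc1ccccc1 | starting material
12 | (3R,7R)-3-hydroxy-7-[(4-methoxybenzyl)oxy]-1-phenyldec-9-en-5-one | O[C@H](CCc1ccccc1)CC(=O)C[C@H](OCc1ccc(OC)cc1)CC=C | intermediate
13 | (3R,5R,7R)-5-hydroxy-7-[(4-methoxybenzyl)oxy]-1-phenyldec-9-en-3-yl acetate | CC(=O)O[C@H](CCc1ccccc1)C[C@H](O)C[C@H](OCc1ccc(OC)cc1)CC=C | intermediate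
14 | (R)-1-[(2R,4R,6R)-6-allyl-2-(4-methoxyphenyl)-1,3-dioxan-4-yl]-4-phenylbutan-2-yl acetate | CC(=O)O[C@H](CCc1ccccc1)C[C@H]1C[C@@H](CC=C)O[C@@H](c2ccc(OC)cc2)O1 | intermediate
15 | (R)-1-[(2R,4R,6R)-2-(4-methoxyphenyl)-6-{(Z)-3-[(S)-6-oxo-3,6-dihydro-2H-pyran-2-yl]allyl}-1,3-dioxan-4-yl]-4-phenylbutan-2-yl acetate | CC(=O)O[C@H](CCc1ccccc1)C[C@H]1C[C@@H](C/C=C\[C@@H]2CC=CC(=O)O2)O[C@@H](c2ccc(OC)cc2)O1 | intermediate
16 | (3R,5R,7R,9Z)-5,7-dihydroxy-10-[(2S)-6-oxo-3,6-dihydro-2H-pyran-2-yl]-1-phenyldec-9-en-3-yl acetate | CC(=O)O[C@H](CCc1ccccc1)C[C@H](O)C[C@H](O)C/C=C\[C@@H]1CC=CC(=O)O1 | target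

**Step count and risks**
Total step count: 9. Longest linear sequence: 8 steps (steps 2 to 9, from 6).

Steps most likely to fail:

1. Step 1. The π-allyl rhodium intermediate may lose a β-hydride from the doubly allylic C5 and divert to a conjugated triene, the rhodium hydride may isomerise the remote olefin, or enantiofacial control may be incomplete. The fallback sets out from acrylic acid 2. Mitsunobu esterification (PPh3, DIAD, THF, 0 °C) of (R)-hexa-1,5-dien-3-ol F1, obtained by kinetic resolution of the commercial racemate, inverts the carbinol and gives ester 4, now isolated. Acrylate ring-closing metathesis (first-generation Grubbs catalyst, Ti(OiPr)4, CH2Cl2, 40 °C) then gives 5, where the route is rejoined.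

2. Step 8. Turnover at the hindered allylic-ester olefin of 5 may be slow, and secondary metathesis may erode the Z-selectivity. The fallback sets out from 5 and 14. Ozonolysis of 5 at the vinyl group only (O3, CH2Cl2, −78 °C, indicator dye, then Me2S) gives (S)-6-oxo-3,6-dihydro-2H-pyran-2-carbaldehyde F2. Ozonolysis of 14 with NaBH4 work-up gives the primary C8 alcohol F3, I2/PPh3/imidazole gives the iodide F4, and PPh3 in MeCN at 80 °C gives the phosphonium iodide F5. Ylide formation (NaN(SiMe3)2, THF, −78 °C) and addition of F2 closes C7=C8 by a Z-selective Wittig reaction and gives 15, where the route is rejoined.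

3. Step 6. The acetate may migrate between the C14 and C12 oxygens, or the aldol may revert, under the Lewis-acidic samarium alkoxide conditions. The fallback sets out from 12. Evans–Saksena reduction (Me4NBH(OAc)3, MeCN/AcOH, −30 °C) gives the 3,5-anti diol (3R,5S,7R)-7-[(4-methoxybenzyl)oxy]-1-phenyldec-9-ene-3,5-diol F6. DDQ with 4 Å sieves engages only the C12 hydroxyl, which closes the six-membered acetal with the syn C10 oxygen, and gives the hydroxy acetal (R)-1-[(2R,4S,6R)-6-allyl-2-(4-methoxyphenyl)-1,3-dioxan-4-yl]-4-phenylbutan-2-ol F7. Acetylation of the free C14 hydroxyl (Ac2O, pyridine, DMAP) gives 14, where the route is rejoined.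

**Further compounds**
F1 | step 1 | (R)-hexa-1,5-dien-3-ol | O[C@H](CC=C)C=C
F2 | step 8 | (S)-6-oxo-3,6-dihydro-2H-pyran-2-carbaldehyde | O=C[C@@H]1CC=CC(=O)O1
F3 | step 8 | primary alcohol from 14 (allyl group shortened to 2-hydroxyethyl, other centers as in 14) | CC(=O)O[C@H](CCc1ccccc1)C[C@H]1C[C@@H](CCO)O[C@@H](c2ccc(OC)cc2)O1
F4 | step 8 | iodide corresponding to F3 (2-iodoethyl) | CC(=O)O[C@H](CCc1ccccc1)C[C@H]1C[C@@H](CCI)O[C@@H](c2ccc(OC)cc2)O1
F5 | step 8 | triphenylphosphonium iodide corresponding to F4 | CC(=O)O[C@H](CCc1ccccc1)C[C@H]1C[C@@H](CC[P+](c2ccccc2)(c2ccccc2)c2ccccc2)O[C@@H](c2ccc(OC)cc2)O1.[I-]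
F6 | step 6 | (3R,5S,7R)-7-[(4-methoxybenzyl)oxy]-1-phenyldec-9-ene-3,5-diol | O[C@H](CCc1ccccc1)C[C@H](O)C[C@H](OCc1ccc(OC)cc1)CC=C
F7 | step 6 | (R)-1-[(2R,4S,6R)-6-allyl-2-(4-methoxyphenyl)-1,3-dioxan-4-yl]-4-phenylbutan-2-ol | O[C@H](CCc1ccccc1)C[C@H]1C[C@@H](CC=C)O[C@@H](c2ccc(OC)cc2)O1
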